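The eta run is your guide, because the theta run is the same flask at the same charge, left to 60 h instead of 20 h.

| flask | starting material | free catalyst | time |
|---|---|---|---|
| eta | 0.0800 M | 0.00640 M |  |
| beta | 0.120 M | 0.00640 M |  |
| epsilon | 0.0800 M | 0.0190 M |  |
| theta | 0.0800 M | 0.00640 M | 60 h |

- eta run (time / h: [product] / M): 1.1: 0.0152; 3.4: 0.0343; 6.6: 0.0485; 10: 0.0552; 15: 0.0587; 20: 0.0593
- beta run (time / h: [product] / M): 1.1: 0.0227; 3.4: 0.0495; 6.6: 0.0667; 10: 0.0745; 15: 0.0793; 20: 0.0809
- epsilon run (time / h: [product] / M): 1.1: 0.0367; 3.4: 0.0642; 6.6: 0.0717; 10: 0.0743; 15: 0.0738; 20: 0.0755

(scatter of a reading: 6 × 10⁻⁴ M)

1. how the opening rate goes with [free catalyst] round the charge of the eta run: the exponent of the rate at two percent of starting material gone to product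
2. how the opening rate goes with [starting material] round the charge of the eta run: the exponent of the rate at two percent of starting material gone to product (one fixed amount of product, the same in the runs compared)
3. product in the theta run at 60 h, as a share of the starting material charged

- Overall: starting material -> product, with free catalyst as catalyst.
- Constant volume, constant temperature.
- An order is taken over about fifteen percent of the charge, up and down.

Bracket the theta yield yourself. The eta readings climb at every step and reach 74.1% of the charge at 20 h, so take that as the floor. For a rough ceiling, use the epsilon run: it has the same starting material and 2.97 times the free catalyst, and it read 94.4% at 20 h.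

To tighten that, use the tail allowance: the gain a run makes between its 10 h and 15 h readings. If each equal interval yields at most 0.5 of the one before, the gains still to come after 15 h cannot add up to more than that gain. In the eta run the allowance is 0.00350 M, and the next interval read 0.171 of it, so this one pair of readings meets the condition. Adding the allowance to the eta 15 h reading gives a ceiling of 77.8%, good to about 1.7 percentage points given the scatter.

The forecast gives 74.8%, inside your bracket, with a range of 73.5% to 77.5% whose low end lies below your floor, and orders of 1 and 1. Its ground for the yield is that “the catalyst is essentially dead by 20 h”.

The theta run gives 77.2%, with orders of 1.0 and 1.0, so the forecast stands within its margins.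

free catalyst + starting material → product + free catalyst (30.82 /M/h); free catalyst + product → spent catalyst + product (1.976 /M/h); 2 starting material → homo dimer (0.4248 /M/h) Theta ends 0.00305 M above the eta 15 h reading, inside the allowance. In the beta run the allowance is 0.00480 M, and its 20 h reading has added 0.00160 M. The forecast's range would fail if either of two steps acting together were taken away. Theta reaches 85.9% without free catalyst turning to spent catalyst on meeting product, and 88.1% without starting material pairing to homo dimer, against a top of 77.5%.

The readings are simulated with constants of no real substance; the scatter is artificial.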